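**Plan**

- Retrosynthesis: the four O–CH3 bonds are cut first (phenol protection), then the tether, numbered C1 to C14 from one benzylic carbon to the other, is cut at C3–C4 and at C11–C12.
- Enabling feature: the eight central methylenes C4–C11 have the carbon skeleton of 2,2'-bithiophene (two thiophene rings joined C2–C2'). Its two free α-carbons C5 and C5' map onto C4 and C11 and are the most acidic positions, so the heterocycle can serve as a masked octane-1,8-diyl dianion.
- Forward: 3-(3,5-dimethoxyphenyl)propanoic acid is reduced and brominated to the arylpropyl bromide (C1–C3 and C12–C14). Two copies are joined to 5,5'-dilithiobithiophene in a single two-directional alkylation; no ring is closed anywhere in the route.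
- Raney Ni then removes both sulfur atoms and saturates the eight ring carbons to (CH2)8, and BBr3 frees the four phenols.
- Stereochemistry: the target is achiral, with no stereocentre and no stereogenic double bond, so nothing has to be controlled.

Key step: step 3

**Route**

Step 1
Reactants: 1 3-(3,5-dimethoxyphenyl)propanoic acid
Product: 2 3-(3,5-dimethoxyphenyl)propan-1-ol
Conditions: LiAlH4 (1.5 equiv), THF, 0 °C → reflux; then H2O, 15% NaOH aq, H2O
Reagents that add atoms: none
Why: Hydride reduction of a carboxylic acid to the primary alcohol with LiAlH4 is routine, and the aryl methyl ethers and the arene are inert to it.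

Step 2
Reactants: 2 3-(3,5-dimethoxyphenyl)propan-1-ol
Product: 3 1-(3-bromopropyl)-3,5-dimethoxybenzene
Conditions: CBr4 (1.2 equiv), PPh3 (1.25 equiv), CH2Cl2, 0 °C → rt
Reagents that add atoms: carbon tetrabromide, BrC(Br)(Br)Br
Why: Appel reaction: the alkoxyphosphonium ion formed from the primary alcohol is displaced by bromide under neutral conditions that leave the electron-rich ring and its ethers untouched.

Step 3
Reactants: 3 1-(3-bromopropyl)-3,5-dimethoxybenzene (2.5 equiv); 4 2,2'-bithiophene
Product: 6 5,5'-bis[3-(3,5-dimethoxyphenyl)propyl]-2,2'-bithiophene, via 5,5'-dilithio-2,2'-bithiophene 5 (not isolated)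
Conditions: 4, n-BuLi (2.1 equiv), TMEDA (2.1 equiv), THF, −78 °C → 0 °C; then 3 (2.5 equiv), DMPU, −78 °C → rt
Reagents that add atoms: none
Why: Butyllithium removes the two α-protons at C5 and C5' of the bithiophene, the most acidic C–H bonds present because each is flanked by sulfur, and each thienyl carbanion then displaces bromide from the primary carbon of 3 by SN2, which forms the C3–C4 and C11–C12 bonds of the future chain. The closest known reaction type is the α-lithiation and alkylation of thiophenes, including the 5,5'-dialkylation of 2,2'-bithiophene with primary alkyl bromides. No ring is closed and no stereocentre is created. The step needs site-selective metalation and substitution in preference to elimination. Lithiation is completed before 3 is added, so no butyllithium is left to metalate the ring C–H between the two methoxy groups, and the thienyl anion is too weak a base to do so. The unhindered primary bromide with DMPU as polar cosolvent favours SN2 over E2, and the excess of 3 drives the second alkylation.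

Step 4
Reactants: 6 5,5'-bis[3-(3,5-dimethoxyphenyl)propyl]-2,2'-bithiophene
Product: 7 1,14-bis(3,5-dimethoxyphenyl)tetradecane
Conditions: Raney Ni (W-2, large excess), H2 (1 atm), EtOH/THF, reflux; filtration through Celite
Reagents that add atoms: none
Why: Raney nickel hydrodesulfurization: hydrogenolysis of the four C–S bonds and saturation of the remaining unsaturation turn each 2,5-disubstituted thiophene into four methylenes, a known route from dialkylthiophenes to alkanes, while aryl methyl ethers and benzene rings are not reduced at atmospheric pressure.

Step 5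
Reactants: 7 1,14-bis(3,5-dimethoxyphenyl)tetradecane
Product: 8 bisnorstriatol, 5,5'-(tetradecane-1,14-diyl)bis(benzene-1,3-diol)
Conditions: BBr3 (8 equiv), CH2Cl2, −78 °C → rt; then MeOH, H2O, 0 °C
Reagents that add atoms: none
Why: Lewis-acid cleavage of aryl methyl ethers: BBr3 coordinates each methoxy oxygen, bromide removes the methyl group by SN2, and hydrolysis of the aryl borates frees the four phenols; the saturated chain offers nothing else to react.

**Compound list**

1 | 3-(3,5-dimethoxyphenyl)propanoic acid | COc1cc(CCC(=O)O)cc(OC)c1 | starting material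
2 | 3-(3,5-dimethoxyphenyl)propan-1-ol | COc1cc(CCCO)cc(OC)c1 | intermediate
3 | 1-(3-bromopropyl)-3,5-dimethoxybenzene | COc1cc(CCCBr)cc(OC)c1 | intermediate
4 | 2,2'-bithiophene | c1csc(c1)-c1cccs1 | starting material
5 | 5,5'-dilithio-2,2'-bithiophene | [Li]c1ccc(s1)-c1ccc([Li])s1 | intermediate
6 | 5,5'-bis[3-(3,5-dimethoxyphenyl)propyl]-2,2'-bithiophene | COc1cc(CCCc2ccc(s2)-c2ccc(CCCc3cc(OC)cc(OC)c3)s2)cc(OC)c1 | intermediate
7 | 1,14-bis(3,5-dimethoxyphenyl)tetradecane | COc1cc(CCCCCCCCCCCCCCc2cc(OC)cc(OC)c2)cc(OC)c1 | intermediate
8 | bisnorstriatol | Oc1cc(O)cc(CCCCCCCCCCCCCCc2cc(O)cc(O)c2)c1 | target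

**Count**

Total step count: 5. Longest linear sequence: 5 steps (1 → 2 → 3 → 6 → 7 → 8); 4 enters at step 3.

**Steps most likely to fail**

Step 3. The second alkylation may stall, or the thienyllithium may act as a base (E2 on the bromide, proton transfer), so that mono-alkylated or unalkylated bithiophene is returned. The fallback inverts the polarity and forms the same two bonds by Negishi coupling. It sets out from 4 and 3. Bromination of 4 with N-bromosuccinimide (2 equiv, DMF, 0 °C → rt) should give 5,5'-dibromo-2,2'-bithiophene F1. Insertion of Zn dust into 3 in the presence of LiCl (THF, 50 °C) should give [3-(3,5-dimethoxyphenyl)propyl]zinc bromide F2. Coupling of F1 with F2 (2.5 equiv) under PdCl2(dppf) catalysis in THF at 60 °C should then deliver 6, where the route is rejoined.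

Step 4. Hydrogenolysis may stop short and leave thiolane or alkene residues, and the waxy product may stay adsorbed on the large excess of nickel. The fallback keeps the C3–C4 and C11–C12 disconnections but replaces the masked C8 unit by a real one, so no desulfurization is needed. It sets out from 3. Mg in THF should give [3-(3,5-dimethoxyphenyl)propyl]magnesium bromide F3. Copper-catalysed sp3–sp3 Grignard coupling (Li2CuCl4, 3 mol%, THF, −10 °C → rt) with commercial 1,8-dibromooctane (BrCCCCCCCCBr, 0.45 equiv) should give 7 directly, rejoining the route before step 5.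

Step 5. Cleavage of four methyl ethers on a waxy, poorly soluble substrate may remain incomplete and give partly methylated phenols, and the free resorcinols may oxidize during a long work-up. The fallback changes the protecting group so that the final unmasking is a mild acetal methanolysis. It sets out from 3 and comes back at 8.
- BBr3 (CH2Cl2, −78 °C → rt) on this small, soluble molecule should give 5-(3-bromopropyl)benzene-1,3-diol F4.
- Chloromethyl methyl ether and iPr2NEt (CH2Cl2, 0 °C → rt) should give 1-(3-bromopropyl)-3,5-bis(methoxymethoxy)benzene F5.
- Alkylation of 5 (generated from 4 as in step 3) with F5 should give 5,5'-bis{3-[3,5-bis(methoxymethoxy)phenyl]propyl}-2,2'-bithiophene F6.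
- Raney Ni as in step 4 should give 1,14-bis[3,5-bis(methoxymethoxy)phenyl]tetradecane F7.
- HCl in MeOH (40 °C) should remove the four acetals and arrive at 8.

**Further compounds**

F1 | step 3 | 5,5'-dibromo-2,2'-bithiophene | Brc1ccc(s1)-c1ccc(Br)s1
F2 | step 3 | [3-(3,5-dimethoxyphenyl)propyl]zinc bromide | COc1cc(CCC[Zn]Br)cc(OC)c1
F3 | step 4 | [3-(3,5-dimethoxyphenyl)propyl]magnesium bromide | COc1cc(CCC[Mg]Br)cc(OC)c1
F4 | step 5 | 5-(3-bromopropyl)benzene-1,3-diol | Oc1cc(O)cc(CCCBr)c1
F5 | step 5 | 1-(3-bromopropyl)-3,5-bis(methoxymethoxy)benzene | COCOc1cc(CCCBr)cc(OCOC)c1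
F6 | step 5 | 5,5'-bis{3-[3,5-bis(methoxymethoxy)phenyl]propyl}-2,2'-bithiophene | COCOc1cc(CCCc2ccc(s2)-c2ccc(CCCc3cc(OCOC)cc(OCOC)c3)s2)cc(OCOC)c1
F7 | step 5 | 1,14-bis[3,5-bis(methoxymethoxy)phenyl]tetradecane | COCOc1cc(CCCCCCCCCCCCCCc2cc(OCOC)cc(OCOC)c2)cc(OCOC)c1
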